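**Retrosynthetic overview**
1. The C1 ketone comes from a late allylic oxidation and the two esters from acylation of (7R,9R)-longip-2-ene-7,9-diol. The diol comes from the tricyclic enone 30 (C9=O, C7=C8) by CBS reduction, directed epoxidation, SmI2 opening and Evans–Saksena reduction.
2. The cyclobutane is closed last. The C4–C10 bond forms by intramolecular alkylation of the C9/C10 dienolate on a C4 mesylate in a cis-fused 6–7 bicycle.
3. The seven-membered ring comes from C7=C8 formation by intramolecular aldol condensation of a neopentyl aldehyde arm with a methyl ketone arm.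
4. The key fragment union is the C5–C6 bond, made by intermolecular Mukaiyama–Michael addition of the isobutyrate silyl ketene acetal to a 4-substituted cyclohexenone. C5 is then reset by Saegusa oxidation and hydroboration.
5. The six-membered ring is made first by an enamine-catalysed Michael addition of an aldehyde to MVK (sets C11) followed by aldol condensation. Ring order: 6, then 7, then 4.

Locants C1–C11 are those of the target skeleton:
- C1 is the ketone carbon and C2=C3(Me) is the enone alkene.
- C4 and C11 are the bridgeheads.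
- C5 (H) and C10 (Me) are the one-carbon bridges.
- C6 is CMe2, C7 and C9 are the ester carbinols, and C8 is CH2.

Assumption: C10 is carried as an inconsequential epimer mixture (4 is racemic) until it is deprotonated in step 15, so it is left undefined in the SMILES of 4–23.

Step 1
Reactants: 1 3-methylpentane-2,4-dione; 2 allyl bromide
Product: 4 3-methylhex-5-en-2-one (racemic), via C-allylated diketone 3 (not isolated)
Conditions: K2CO3, EtOH, reflux, 16 h
Reagents that add atoms: none
Why: C-alkylation of the β-diketone enolate gives a non-enolisable diketone that ethanol/carbonate cleaves at once by retro-Claisen deacetylation, so the mono-ketone carrying C8–C11 and the C10 methyl forms in one pot (its stereocentre is erased later).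

Step 2
Reactants: 4 3-methylhex-5-en-2-one
Product: 5 2-methyl-2-(pent-4-en-2-yl)-1,3-dioxolane
Conditions: ethylene glycol, p-TsOH (cat.), toluene, Dean–Stark, reflux
Reagents that add atoms: ethylene glycol, OCCO
Why: Acid-catalysed ketalisation with azeotropic water removal masks the future C9 ketone against enamine catalysis, hydride, borane and base.

Step 3
Reactants: 5 2-methyl-2-(pent-4-en-2-yl)-1,3-dioxolane
Product: 7 3-(2-methyl-1,3-dioxolan-2-yl)butanal, via secondary ozonide 6 (not isolated)
Conditions: O3, CH2Cl2, −78 °C; then Me2S, −78 °C to rt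
Reagents that add atoms: ozone, [O-][O+]=O
Why: Ozonolysis with reductive work-up cleaves the only alkene and gives the aldehyde carbon that becomes C5, and the neutral cold conditions leave the dioxolane intact.

Step 4
Reactants: 7 3-(2-methyl-1,3-dioxolan-2-yl)butanal; 8 but-3-en-2-one (MVK)
Product: 9 (2S)-2-[1-(2-methyl-1,3-dioxolan-2-yl)ethyl]-5-oxohexanal
Conditions: (S)-2-(methoxydiphenylmethyl)pyrrolidine (5 mol %), ethyl 3,4-dihydroxybenzoate (20 mol %), neat, 4 °C
Reagents that add atoms: none
Why: In this enamine-catalysed asymmetric Michael addition the (S)-diarylprolinol ether blocks one face of the E-enamine, so MVK attacks the open face, which sets C11 (2S in 9) and joins C11 to C1.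

Step 5
Reactants: 9 (2S)-2-[1-(2-methyl-1,3-dioxolan-2-yl)ethyl]-5-oxohexanal
Product: 11 (4R)-4-[1-(2-methyl-1,3-dioxolan-2-yl)ethyl]cyclohex-2-en-1-one, via β-hydroxy ketone 10 (not isolated)
Conditions: LiOH (cat.), i-PrOH, rt
Reagents that add atoms: none
Why: Intramolecular aldol condensation (Robinson-type closure) of the methyl ketone onto the aldehyde closes the six-membered ring under mild base without disturbing the γ-stereocentre C11.

Step 6
Reactants: 11 (4R)-4-[1-(2-methyl-1,3-dioxolan-2-yl)ethyl]cyclohex-2-en-1-one; 12 1-methoxy-2-methyl-1-(trimethylsilyloxy)prop-1-ene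
Product: 13 methyl 2-methyl-2-{trans-6-[1-(2-methyl-1,3-dioxolan-2-yl)ethyl]-3-(trimethylsilyloxy)cyclohex-2-en-1-yl}propanoate
Conditions: 12 (1.5 equiv), MeCN, 55 °C (no Lewis acid)
Reagents that add atoms: none
Why: This Mukaiyama–Michael addition under neutral conditions (ketal-safe) forges the congested C5–C6 bond with its quaternary carbon anti to the C11 side chain, and silyl transfer gives the regiodefined C3=C4 silyl enol ether.

Step 7
Reactants: 13 Michael adduct silyl enol ether
Product: 14 methyl 2-methyl-2-{(6S)-6-[1-(2-methyl-1,3-dioxolan-2-yl)ethyl]-3-oxocyclohex-1-en-1-yl}propanoate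
Conditions: Pd(OAc)2 (1.05 equiv), MeCN, rt
Reagents that add atoms: none
Why: Saegusa–Ito oxidation of the regiodefined silyl enol ether (syn β-hydride elimination of C5–H) restores C4=C5 and deliberately erases the trans-configured C5 so that it can be reset by hydrogen delivery.

Step 8
Reactants: 14 enone ester
Product: 15 (1S,4S)-3-(1-hydroxy-2-methylpropan-2-yl)-4-[1-(2-methyl-1,3-dioxolan-2-yl)ethyl]cyclohex-2-en-1-ol
Conditions: LiAlH4, Et2O, −20 to 0 °C; Fieser work-up
Reagents that add atoms: none
Why: LiAlH4 reduces the hindered ester to the neopentyl alcohol and the β,β-disubstituted enone 1,2, with axial hydride attack anti to the pseudoaxial C11 side chain giving the pseudoequatorial C3 alcohol cis to that chain.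

Step 9
Reactants: 15 enediol
Product: 16 bis(tert-butyldimethylsilyl) ether of 15
Conditions: TBSCl (2.5 equiv), imidazole, DMAP (cat.), DMF, 40 °C
Reagents that add atoms: tert-butyldimethylsilyl chloride, CC(C)(C)[Si](C)(C)Cl
Why: Corey silylation protects both hydroxyls so that only the new C4 hydroxyl is free after hydroboration.

Step 10
Reactants: 16 bis-silyl ether
Product: 18 cyclohexanol with C4-OH trans to C3-OTBS and to the C5 arm (C5 and C11 arms cis), via C4 alkylborane 17 (not isolated)
Conditions: BH3·THF (3 equiv), THF, 0 °C to rt; then 3 M NaOH, 30% H2O2, 0 °C to rt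
Reagents that add atoms: borane (as BH3·THF), B; hydrogen peroxide, OO
Why: In this hydroboration–oxidation BH3 adds syn, with boron on the less substituted C4, from the face opposite the C11 chain (held pseudoaxial by A1,2 strain with the tert-alkyl group) and the C3 silyl ether, so H reaches C5 from that face, the two arms become cis, and retentive oxidation leaves C4-OH trans to its neighbours.

Step 11
Reactants: 18 C4 alcohol
Product: 19 C4 methanesulfonate of 18
Conditions: MsCl, Et3N, CH2Cl2, 0 °C
Reagents that add atoms: methanesulfonyl chloride, CS(=O)(=O)Cl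
Why: Mesylation via sulfene tolerates the hindered equatorial alcohol and installs the leaving group with retention at C4.

Step 12
Reactants: 19 mesylate
Product: 20 keto alcohol (C9 methyl ketone and C7 primary alcohol free; C3-OTBS and C4-OMs kept)
Conditions: 1 M aq HCl/THF (1:3), rt
Reagents that add atoms: water, O
Why: Dilute acid hydrolyses the dioxolane and the primary silyl ether, while the hindered secondary TBS ether next to the electron-withdrawing mesylate and the mesylate itself survive.

Step 13
Reactants: 20 keto alcohol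
Product: 21 keto aldehyde (C7 neopentyl aldehyde, C9 methyl ketone)
Conditions: TPAP (5 mol %), NMO, 4 Å MS, CH2Cl2, rt
Reagents that add atoms: none
Why: The neutral Ley–Griffith oxidation takes the neopentyl alcohol to the non-enolisable aldehyde without touching the mesylate, silyl ether or ketone arm.

Step 14
Reactants: 21 keto aldehyde
Product: 23 cis-fused bicyclo[5.4.0]undecenone (C9=O, C7=C8, C4-OMs, C3-OTBS), via bicyclic β-hydroxy ketone 22 (not isolated)
Conditions: piperidine (20 mol %), AcOH (20 mol %), 4 Å MS, toluene, 70 °C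
Reagents that add atoms: none
Why: In this amine-catalysed intramolecular aldol condensation the amine forms the less substituted C8 enamine, the non-enolisable C7 aldehyde is the only acceptor, and only the seven-ring aldol can dehydrate, so the reversible five-ring aldol through C10 drains into the cycloheptenone.

Step 15
Reactants: 23 bicyclic enone mesylate
Product: 25 tricyclic enone silyl ether (3-TBSO-3-demethyl-longip-7-en-9-one), via potassium dienolate 24 (not isolated)
Conditions: KHMDS (1.2 equiv), THF (0.01 M), −78 to 45 °C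
Reagents that add atoms: none
Why: In this intramolecular enolate alkylation (copaene/longipinene precedent) C10–H is the only acidic site, the axial C10 of the endocyclic dienolate lies 1,3-diaxial to C4 and nearly collinear with the equatorial C–OMs bond, O-alkylation is geometrically impossible, and SN2 inversion at C4 closes the cyclobutane while the seven-membered ring forces C9 anti and the methyl syn to the C1–C3 bridge, converging both C10 epimers.

Step 16
Reactants: 25 tricyclic enone silyl ether
Product: 26 3-hydroxy-3-demethyl-longip-7-en-9-one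
Conditions: 48% aq HF, MeCN, rt
Reagents that add atoms: none
Why: Desilylation with HF frees the C3 alcohol, and the enone and cyclobutane are inert to it.

Step 17
Reactants: 26 hydroxy enone
Product: 27 3-demethyl-longip-7-ene-3,9-dione
Conditions: TPAP (5 mol %), NMO, 4 Å MS, CH2Cl2, rt
Reagents that add atoms: none
Why: Ley–Griffith oxidation gives the nopinone-type C3 ketone and removes the auxiliary C3 stereocentre.

Step 18
Reactants: 27 enedione
Product: 29 C3 enol triflate (C2=C3), via potassium enolate 28 (not isolated)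
Conditions: KHMDS, THF, −78 °C; then PhNTf2, −78 to 0 °C
Reagents that add atoms: N-phenylbis(trifluoromethanesulfonimide), O=S(=O)(N(c1ccccc1)S(=O)(=O)C(F)(F)F)C(F)(F)F
Why: Deprotonation can occur only at C2 (C4 is a bridgehead and the C9 enone has no enolisable hydrogen), so enolate triflation gives a single enol triflate.

Step 19
Reactants: 29 enol triflate
Product: 30 longipina-2,7-dien-9-one
Conditions: Me2Zn (1.5 equiv), Pd(dppf)Cl2 (5 mol %), THF, 50 °C
Reagents that add atoms: dimethylzinc, C[Zn]C
Why: Negishi cross-coupling replaces triflate by methyl and fixes C2=C3(Me) regiospecifically, and dimethylzinc does not attack the hindered enone.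

Step 20
Reactants: 30 longipina-2,7-dien-9-one
Product: 31 (9S)-longipina-2,7-dien-9-ol
Conditions: (R)-Me-CBS (20 mol %), catecholborane (1.8 equiv), toluene, −78 °C
Reagents that add atoms: none
Why: In this Corey–Bakshi–Shibata reduction the nearly Cs-symmetric enone offers no facial bias, so the catalyst decides, with quaternary C10 as the large and vinylic C8 as the small group, giving the (9S)-allylic alcohol as a relay stereocentre by clean 1,2-reduction.

Step 21
Reactants: 31 (9S)-allylic alcohol
Product: 32 7,8-epoxy-(9R)-alcohol (epoxide syn to OH)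
Conditions: VO(acac)2 (3 mol %), t-BuOOH (1.5 equiv, decane), CH2Cl2, 0 °C
Reagents that add atoms: tert-butyl hydroperoxide, CC(C)(C)OO
Why: Hydroxyl-directed vanadium epoxidation (Sharpless–Michaelson) delivers oxygen syn to the C9 hydroxyl and ignores the isolated C2=C3 alkene, which places the C7–O bond on the C4 side (7S).

Step 22
Reactants: 32 epoxy alcohol
Product: 33 7,8-epoxylongip-2-en-9-one
Conditions: TPAP (5 mol %), NMO, 4 Å MS, CH2Cl2, rt
Reagents that add atoms: none
Why: Ley–Griffith oxidation removes the relay stereocentre and gives the α,β-epoxy ketone under neutral conditions.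

Step 23
Reactants: 33 epoxy ketone
Product: 34 (7R)-7-hydroxylongip-2-en-9-one
Conditions: SmI2 (2.5 equiv), THF/MeOH (4:1), −90 °C
Reagents that add atoms: none
Why: SmI2 reduction of an α,β-epoxy ketone (Molander) cleaves only the Cα–O bond (C8–O) through the ketyl/enolate, giving the β-hydroxy ketone with C7 untouched.

Step 24
Reactants: 34 β-hydroxy ketone
Product: 35 (7R,9R)-longip-2-ene-7,9-diol
Conditions: Me4NBH(OAc)3 (6 equiv), MeCN/AcOH (1:1), −30 °C
Reagents that add atoms: none
Why: In the Evans–Saksena reduction the C7-bound acetoxyborohydride delivers hydride intramolecularly to C9 from the face of the C7 oxygen, giving the trans (anti) 1,3-diol and hence (9R).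

Step 25
Reactants: 35 (7R,9R)-diol; 36 3-methylbut-2-enoyl chloride
Product: 37 (7R,9R)-longip-2-ene-7,9-diyl bis(3-methylbut-2-enoate)
Conditions: 36 (6 equiv), DMAP (20 mol %), pyridine/CH2Cl2, 40 °C
Reagents that add atoms: none
Why: DMAP-catalysed acylation with excess acid chloride esterifies both neopentylic secondary alcohols with retention at C7 and C9.

Step 26
Reactants: 37 diester
Product: 38 target, (4R,5S,7R,9R,10R,11R)-7,9-bis(3-methylbut-2-enoyloxy)longip-2-en-1-one
Conditions: Rh2(cap)4 (1 mol %), t-BuOOH (70% aq, 10 equiv), 1,2-dichloroethane, 40 °C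
Reagents that add atoms: tert-butyl hydroperoxide, CC(C)(C)OO
Why: Dirhodium caprolactamate/t-BuOOH allylic oxidation attacks the only secondary allylic C–H bonds of the electron-rich trisubstituted alkene (C1, the position at which α-pinene gives verbenone), and the electron-poor senecioate alkenes stay inert.

**Compound list**
1 | 3-methylpentane-2,4-dione | CC(=O)C(C)C(C)=O | starting material
2 | allyl bromide | C=CCBr | starting material
3 | 3-allyl-3-methylpentane-2,4-dione | CC(=O)C(C)(CC=C)C(C)=O | intermediate
4 | 3-methylhex-5-en-2-one (racemic) | CC(=O)C(C)CC=C | intermediate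
5 | 2-methyl-2-(pent-4-en-2-yl)-1,3-dioxolane | C=CCC(C)C1(C)OCCO1 | intermediate
6 | secondary ozonide of 5 | CC(CC1OCOO1)C1(C)OCCO1 | intermediate
7 | 3-(2-methyl-1,3-dioxolan-2-yl)butanal | O=CCC(C)C1(C)OCCO1 | intermediate
8 | but-3-en-2-one | CC(=O)C=C | starting material
9 | (2S)-2-[1-(2-methyl-1,3-dioxolan-2-yl)ethyl]-5-oxohexanal | O=C[C@@H](CCC(C)=O)C(C)C1(C)OCCO1 | intermediate
10 | 3-hydroxy-4-[1-(2-methyl-1,3-dioxolan-2-yl)ethyl]cyclohexanone | O=C1CC(O)[C@@H](CC1)C(C)C1(C)OCCO1 | intermediate
11 | (4R)-4-[1-(2-methyl-1,3-dioxolan-2-yl)ethyl]cyclohex-2-en-1-one | O=C1C=C[C@@H](CC1)C(C)C1(C)OCCO1 | intermediate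
12 | 1-methoxy-2-methyl-1-(trimethylsilyloxy)prop-1-ene | COC(O[Si](C)(C)C)=C(C)C | starting material
13 | trans Michael adduct, C3=C4 TMS enol ether | COC(=O)C(C)(C)[C@@H]1C=C(O[Si](C)(C)C)CC[C@H]1C(C)C1(C)OCCO1 | intermediate
14 | (6S)-3-substituted enone ester | COC(=O)C(C)(C)C1=CC(=O)CC[C@H]1C(C)C1(C)OCCO1 | intermediate
15 | (1S,4S)-enediol | OCC(C)(C)C1=C[C@@H](O)CC[C@H]1C(C)C1(C)OCCO1 | intermediate
16 | bis-TBS ether of 15 | CC(C)(C)[Si](C)(C)OCC(C)(C)C1=C[C@@H](O[Si](C)(C)C(C)(C)C)CC[C@H]1C(C)C1(C)OCCO1 | intermediate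
17 | C4 alkylborane | CC(C)(C)[Si](C)(C)OCC(C)(C)[C@H]1[C@H](B)[C@@H](O[Si](C)(C)C(C)(C)C)CC[C@H]1C(C)C1(C)OCCO1 | intermediate
18 | C4 alcohol (C3-OTBS, C5 arm and C11 arm on one face, C4-OH on the other) | CC(C)(C)[Si](C)(C)OCC(C)(C)[C@H]1[C@H](O)[C@@H](O[Si](C)(C)C(C)(C)C)CC[C@H]1C(C)C1(C)OCCO1 | intermediate
19 | C4 mesylate of 18 | CC(C)(C)[Si](C)(C)OCC(C)(C)[C@H]1[C@H](OS(C)(=O)=O)[C@@H](O[Si](C)(C)C(C)(C)C)CC[C@H]1C(C)C1(C)OCCO1 | intermediate
20 | keto alcohol | OCC(C)(C)[C@H]1[C@H](OS(C)(=O)=O)[C@@H](O[Si](C)(C)C(C)(C)C)CC[C@H]1C(C)C(C)=O | intermediate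
21 | keto aldehyde | O=CC(C)(C)[C@H]1[C@H](OS(C)(=O)=O)[C@@H](O[Si](C)(C)C(C)(C)C)CC[C@H]1C(C)C(C)=O | intermediate
22 | bicyclic β-hydroxy ketone (C7-OH) | O=C1CC(O)C(C)(C)[C@H]2[C@H](OS(C)(=O)=O)[C@@H](O[Si](C)(C)C(C)(C)C)CC[C@H]2C1C | intermediate
23 | cis-fused bicyclic enone mesylate | O=C1C=CC(C)(C)[C@H]2[C@H](OS(C)(=O)=O)[C@@H](O[Si](C)(C)C(C)(C)C)CC[C@H]2C1C | intermediate
24 | potassium C9/C10 dienolate of 23 | [K+].[O-]C1C=CC(C)(C)[C@H]2[C@H](OS(C)(=O)=O)[C@@H](O[Si](C)(C)C(C)(C)C)CC[C@H]2C=1C | intermediate
25 | tricyclic enone, C3-OTBS syn to the C10 bridge | C1=CC(=O)[C@@]2(C)[C@@H]3CC[C@H](O[Si](C)(C)C(C)(C)C)[C@H]2[C@@H]3C1(C)C | intermediate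
26 | tricyclic hydroxy enone | C1=CC(=O)[C@@]2(C)[C@@H]3CC[C@H](O)[C@H]2[C@@H]3C1(C)C | intermediate
27 | tricyclic ene-3,9-dione | C1=CC(=O)[C@@]2(C)[C@@H]3CCC(=O)[C@H]2[C@@H]3C1(C)C | intermediate
28 | potassium C2=C3 enolate of 27 | [K+].C1=CC(=O)[C@@]2(C)[C@@H]3CC=C([O-])[C@H]2[C@@H]3C1(C)C | intermediate
29 | C3 enol triflate | C1=CC(=O)[C@@]2(C)[C@@H]3CC=C(OS(=O)(=O)C(F)(F)F)[C@H]2[C@@H]3C1(C)C | intermediate
30 | longipina-2,7-dien-9-one | C1=CC(=O)[C@@]2(C)[C@@H]3CC=C(C)[C@H]2[C@@H]3C1(C)C | intermediate
31 | (9S)-longipina-2,7-dien-9-ol | C1=C[C@H](O)[C@@]2(C)[C@@H]3CC=C(C)[C@H]2[C@@H]3C1(C)C | intermediate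
32 | 7,8-epoxy-(9R)-alcohol, epoxide syn to OH | O1[C@@H]2[C@H]1[C@H](O)[C@@]3(C)[C@@H]4CC=C(C)[C@H]3[C@@H]4C2(C)C | intermediate
33 | 7,8-epoxylongip-2-en-9-one | O1[C@@H]2[C@H]1C(=O)[C@@]3(C)[C@@H]4CC=C(C)[C@H]3[C@@H]4C2(C)C | intermediate
34 | (7R)-7-hydroxylongip-2-en-9-one | O[C@@H]1CC(=O)[C@@]2(C)[C@@H]3CC=C(C)[C@H]2[C@@H]3C1(C)C | intermediate
35 | (7R,9R)-longip-2-ene-7,9-diol | O[C@@H]1C[C@@H](O)[C@@]2(C)[C@@H]3CC=C(C)[C@H]2[C@@H]3C1(C)C | intermediate
36 | 3-methylbut-2-enoyl chloride | CC(C)=CC(=O)Cl | starting material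
37 | (7R,9R)-longip-2-ene-7,9-diyl bis(3-methylbut-2-enoate) | CC(C)=CC(=O)O[C@@H]1C[C@@H](OC(=O)C=C(C)C)[C@@]2(C)[C@@H]3CC=C(C)[C@H]2[C@@H]3C1(C)C | intermediate
38 | CNP0105062.1 | CC(C)=CC(=O)O[C@@H]1C[C@@H](OC(=O)C=C(C)C)[C@@]2(C)[C@@H]3C(=O)C=C(C)[C@H]2[C@@H]3C1(C)C | target

**Total step count:** 26. **Longest linear sequence:** 26 steps from 1, because all coupling partners (2, 8, 12, 36) are commercial.

**Steps most likely to fail**

Step 14 (seven-membered aldol condensation). The C10 enol can close a five-membered aldol instead, and the closure may stall.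
- The fallback sets out from 21 and comes back at 23.
- It replaces the reversible amine-catalysed condensation by an irreversible, regiodefined kinetic aldol.
- c-Hex2BCl/Et3N (Et2O, −78 °C) forms only the terminal C8 boron enolate, which closes onto the C7 aldehyde.
- The β-hydroxy ketone 22 is isolated after oxidative work-up.
- Its single free hydroxyl is converted with MsCl/Et3N into the β-mesyloxy ketone F1.
- DBU then eliminates it (E1cB) to give 23.

Step 15 (cyclobutane closure that forms a quaternary centre). The potassium dienolate may be too weak a nucleophile for the hindered secondary mesylate.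
- The fallback sets out from 23 and comes back at 25.
- It changes the nucleophile class to a metallated hydrazone.
- Me2NNH2 with catalytic AcOH (EtOH, 60 °C) gives the N,N-dimethylhydrazone F2.
- LDA (THF, 0 °C to rt) generates the far more nucleophilic C10 aza-enolate, which displaces the mesylate with the same geometry to give the tricyclic N,N-dimethylhydrazone F3.
- Cu(OAc)2 in aqueous THF hydrolyses F3 to 25.

Step 20 (CBS discrimination between a quaternary carbon and a vinyl group).
- The fallback sets out from 30 and comes back at 34, bypassing 31–33.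
- Copper-catalysed enantioselective conjugate borylation puts boron on C7 under ligand control (CuCl/NaOt-Bu, Josiphos-type ligand, B2pin2, MeOH, THF), giving the C7 pinacol boronate F4.
- NaBO3·4H2O (THF/H2O) oxidises it with retention to 34.

**Further compounds**
F1 | step 14 | β-mesyloxy ketone | O=C1CC(OS(C)(=O)=O)C(C)(C)[C@H]2[C@H](OS(C)(=O)=O)[C@@H](O[Si](C)(C)C(C)(C)C)CC[C@H]2C1C
F2 | step 15 | N,N-dimethylhydrazone | CN(C)N=C1C=CC(C)(C)[C@H]2[C@H](OS(C)(=O)=O)[C@@H](O[Si](C)(C)C(C)(C)C)CC[C@H]2C1C
F3 | step 15 | tricyclic N,N-dimethylhydrazone | C1=CC(=NN(C)C)[C@@]2(C)[C@@H]3CC[C@H](O[Si](C)(C)C(C)(C)C)[C@H]2[C@@H]3C1(C)C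
F4 | step 20 | C7 pinacol boronate | CC1(C)OB(OC1(C)C)[C@@H]1CC(=O)[C@@]2(C)[C@@H]3CC=C(C)[C@H]2[C@@H]3C1(C)C
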